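The feature exploited is the unsubstituted CH2 of the oxirane ring: cutting its two bonds, quaternary C–CH2 and CH2–O, leaves an aryl ketone in which the benzene ring and the CH2O arm are both attached to the carbonyl carbon from the start. One operation, a catalytic enantioselective Corey–Chaykovsky methylene transfer, then forms both bonds, closes the three-membered ring and sets the only stereocentre. The precursor is an α-silyloxy aryl ketone with the phenol as allyl ether and the benzylic alcohol already as its pentanoate. It is reached in four linear steps through an aryllithium and a Weinreb amide, and three steps (desilylation, acetylation, deallylation with in-flask isobutyrylation) finish the target.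

Key step: step 7

Assumption: the (S)-binaphthoxide catalyst is taken to be the antipode that delivers the methylene group to the ketone face leading to the (S)-oxirane (aryl as the large flank, CH2OSi as the small one); if the sense proves opposite, the (R)-catalyst is used with no other change.

Step 1
Reactants: 1 methyl 4-bromo-3-hydroxybenzoate; 2 allyl bromide
Product: 3 methyl 4-bromo-3-(prop-2-en-1-yloxy)benzoate
Conditions: K2CO3, DMF, rt
Reagents that add atoms: allyl bromide C=CCBr
Why: Williamson ether synthesis: the potassium phenoxide displaces bromide from allyl bromide by SN2 substitution, while the methyl ester and the aryl bromide are inert to K2CO3 in DMF at room temperature.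

Step 2
Reactants: 3 methyl 4-bromo-3-(prop-2-en-1-yloxy)benzoate
Product: 4 [4-bromo-3-(prop-2-en-1-yloxy)phenyl]methanol
Conditions: i-Bu2AlH (2.5 equiv), CH2Cl2, −78 → 0 °C; aq. potassium sodium tartrate
Reagents that add atoms: none
Why: Hydride reduction of an ester: two hydride transfers from i-Bu2AlH take the methyl ester to the benzylic alcohol at low temperature, and this reagent touches neither the aryl bromide nor the allyl ether.

Step 3
Reactants: 5 methyl 2-[(tert-butyldimethylsilyl)oxy]acetate; 6 N,O-dimethylhydroxylamine hydrochloride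
Product: 7 2-[(tert-butyldimethylsilyl)oxy]-N-methoxy-N-methylacetamide
Conditions: i-PrMgCl (3 equiv), THF, −20 → 0 °C
Reagents that add atoms: N,O-dimethylhydroxylamine hydrochloride CNOC.Cl
Why: Weinreb amide formation by aminolysis of an ester: the chloromagnesium amide generated from 6 and i-PrMgCl adds to the ester carbonyl and expels methoxide, the silyl ether being stable to the cold basic medium.

Step 4
Reactants: 4 [4-bromo-3-(prop-2-en-1-yloxy)phenyl]methanol; 7 2-[(tert-butyldimethylsilyl)oxy]-N-methoxy-N-methylacetamide
Product: 10 2-[(tert-butyldimethylsilyl)oxy]-1-[4-(hydroxymethyl)-2-(prop-2-en-1-yloxy)phenyl]ethan-1-one, via dilithio aryl species 8 (not isolated), via tetrahedral lithium adduct 9 (not isolated)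
Conditions: n-BuLi (2.1 equiv), THF, −78 °C; then 7, −78 → −20 °C; H2O
Reagents that add atoms: 2-[(tert-butyldimethylsilyl)oxy]-N-methoxy-N-methylacetamide CON(C)C(=O)CO[Si](C)(C)C(C)(C)C
Why: Bromine–lithium exchange followed by Weinreb ketone synthesis: the first equivalent of n-BuLi forms the lithium alkoxide and the second exchanges the bromide at −78 °C, and the aryllithium adds only once to 7 because the chelated adduct 9 holds until the aqueous quench, so that the α-silyloxy ketone appears only when no nucleophile is left.

Step 5
Reactants: 10 2-[(tert-butyldimethylsilyl)oxy]-1-[4-(hydroxymethyl)-2-(prop-2-en-1-yloxy)phenyl]ethan-1-one; 11 pentanoyl chloride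
Product: 12 3-(allyloxy)-4-{2-[(tert-butyldimethylsilyl)oxy]acetyl}benzyl pentanoate
Conditions: pyridine, DMAP (cat.), CH2Cl2, 0 °C
Reagents that add atoms: pentanoyl chloride CCCCC(Cl)=O
Why: Esterification of the only free hydroxyl group by an acid chloride under nucleophilic catalysis (pyridine, DMAP), conditions under which the α-silyloxy ketone, the silyl ether and the allyl ether are unchanged.

Step 6
Reactants: 13 trimethylsulfoxonium chloride
Product: 14 dimethylsulfoxonium methylide (filtered, titrated THF solution)
Conditions: NaH, THF, reflux; filtration under argon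
Reagents that add atoms: none
Why: Deprotonation of a sulfoxonium salt to its ylide (the reagent of the Corey–Chaykovsky reaction): NaH removes a methyl proton, and because NaCl is insoluble in THF, filtration gives a salt-free solution that can be titrated and dosed exactly.

Step 7
Reactants: 12 3-(allyloxy)-4-{2-[(tert-butyldimethylsilyl)oxy]acetyl}benzyl pentanoate; 14 dimethylsulfoxonium methylide
Product: 16 3-(allyloxy)-4-[(2S)-2-{[(tert-butyldimethylsilyl)oxy]methyl}oxiran-2-yl]benzyl pentanoate, via sulfoxonium alkoxide betaine 15 (not isolated)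
Conditions: 14 (1.2 equiv), LaLi3[(S)-binaphthoxide]3 (5 mol %), (2,4,6-(MeO)3C6H2)3P=O (5 mol %), 5 Å molecular sieves, THF, rt
Reagents that add atoms: dimethylsulfoxonium methylide C[S+](C)(=O)[CH2-]
Why: Proposed new method: Lewis-acid activation of the ketone oxygen at the trivalent lanthanum centre (made more reactive by the phosphine oxide ligand) and delivery of ylide 14 from a lithium binaphthoxide site of the same complex should form the C–C bond on one face of the carbonyl and give sulfoxonium alkoxide 15; the closest known reaction type is the catalytic asymmetric Corey–Chaykovsky epoxidation of aryl methyl ketones with this lanthanum–lithium binaphthoxide system, which has not been shown for α-silyloxymethyl ketones. The alkoxide oxygen of 15 then attacks the adjacent CH2 carbon with loss of dimethyl sulfoxide in a 3-exo-tet closure, which forms the oxirane ring. The one new stereocentre is set in the addition step under catalyst control by the (S)-binaphthoxide framework and is not touched by the closure, which occurs at the CH2 carbon. The step needs facial selectivity at the carbonyl, and the substrate secures it by offering two flanks of clearly different size, the twisted ortho-allyloxyaryl group and the CH2OSi arm, whose bulky silyl group also keeps that oxygen from chelating the metal. It also needs chemoselectivity for the ketone over the pentanoate, which an unactivated alkyl ester should show toward a stabilised sulfoxonium ylide at room temperature when only a small excess of 14 is used. A free ortho phenol would be deprotonated by the ylide and would make the carbonyl unreactive, hence the allyl ether.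

Step 8
Reactants: 16 3-(allyloxy)-4-[(2S)-2-{[(tert-butyldimethylsilyl)oxy]methyl}oxiran-2-yl]benzyl pentanoate
Product: 17 3-(allyloxy)-4-[(2R)-2-(hydroxymethyl)oxiran-2-yl]benzyl pentanoate
Conditions: Bu4NF, AcOH (1:1), THF, 0 °C → rt
Reagents that add atoms: none
Why: Fluoride-induced cleavage of a silyl ether, buffered by acetic acid so that no free alkoxide arises that could attack the pentanoate or start a Payne-type migration at the oxirane; the stereocentre is untouched, and the descriptor becomes R only because CH2OH ranks below the ring CH2.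

Step 9
Reactants: 17 3-(allyloxy)-4-[(2R)-2-(hydroxymethyl)oxiran-2-yl]benzyl pentanoate; 18 acetic anhydride
Product: 19 4-[(2S)-2-(acetoxymethyl)oxiran-2-yl]-3-(allyloxy)benzyl pentanoate
Conditions: pyridine, DMAP (cat.), CH2Cl2, 0 °C
Reagents that add atoms: acetic anhydride CC(=O)OC(C)=O
Why: Acetylation of a primary alcohol by acetic anhydride under pyridine and DMAP, a base-buffered medium that the acid-sensitive tertiary benzylic oxirane should tolerate; the stereocentre is not involved and the descriptor returns to S for priority reasons alone.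

Step 10
Reactants: 19 4-[(2S)-2-(acetoxymethyl)oxiran-2-yl]-3-(allyloxy)benzyl pentanoate; 20 isobutyryl chloride
Product: 22 4-[(2S)-2-(acetoxymethyl)oxiran-2-yl]-3-(isobutyryloxy)benzyl pentanoate, via tributylstannyl aryloxide 21 (not isolated)
Conditions: Pd(PPh3)4 (5 mol %), Bu3SnH (1.1 equiv, slow addition), CH2Cl2, rt; then i-PrCOCl, 0 °C
Reagents that add atoms: isobutyryl chloride CC(C)C(Cl)=O
Why: Palladium-catalysed hydrostannolysis of an allyl aryl ether followed by acylation of the tin aryloxide: zerovalent palladium ionises the allyl–oxygen bond, Bu3SnH reduces the π-allyl complex to propene and leaves the covalent stannyl ether 21, which the acid chloride converts into the aryl ester in the same flask, so that a free phenoxide next to the oxirane and the acetate never builds up.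

Compound list
1 | methyl 4-bromo-3-hydroxybenzoate | COC(=O)c1ccc(Br)c(O)c1 | starting material
2 | allyl bromide (3-bromoprop-1-ene) | C=CCBr | starting material
3 | methyl 4-bromo-3-(prop-2-en-1-yloxy)benzoate | COC(=O)c1ccc(Br)c(OCC=C)c1 | intermediate
4 | [4-bromo-3-(prop-2-en-1-yloxy)phenyl]methanol | OCc1ccc(Br)c(OCC=C)c1 | intermediate
5 | methyl 2-[(tert-butyldimethylsilyl)oxy]acetate | COC(=O)CO[Si](C)(C)C(C)(C)C | starting material
6 | N,O-dimethylhydroxylamine hydrochloride | CNOC.Cl | starting material
7 | 2-[(tert-butyldimethylsilyl)oxy]-N-methoxy-N-methylacetamide | CON(C)C(=O)CO[Si](C)(C)C(C)(C)C | intermediate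
8 | lithium [4-lithio-3-(prop-2-en-1-yloxy)phenyl]methanolate | [Li]OCc1ccc([Li])c(OCC=C)c1 | intermediate
9 | dilithium salt of the tetrahedral adduct 2-[(tert-butyldimethylsilyl)oxy]-1-[4-(hydroxymethyl)-2-(prop-2-en-1-yloxy)phenyl]-1-[methoxy(methyl)amino]ethan-1-ol (either configuration at the new carbon) | [Li]OCc1ccc(C(O[Li])(CO[Si](C)(C)C(C)(C)C)N(C)OC)c(OCC=C)c1 | intermediate
10 | 2-[(tert-butyldimethylsilyl)oxy]-1-[4-(hydroxymethyl)-2-(prop-2-en-1-yloxy)phenyl]ethan-1-one | OCc1ccc(C(=O)CO[Si](C)(C)C(C)(C)C)c(OCC=C)c1 | intermediate
11 | pentanoyl chloride | CCCCC(Cl)=O | starting material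
12 | 3-(allyloxy)-4-{2-[(tert-butyldimethylsilyl)oxy]acetyl}benzyl pentanoate | CCCCC(=O)OCc1ccc(C(=O)CO[Si](C)(C)C(C)(C)C)c(OCC=C)c1 | intermediate
13 | trimethylsulfoxonium chloride | C[S+](C)(C)=O.[Cl-] | starting material
14 | dimethylsulfoxonium methylide | C[S+](C)(=O)[CH2-] | intermediate
15 | 3-(allyloxy)-4-[(2R)-1-[(tert-butyldimethylsilyl)oxy]-3-(dimethyloxosulfonio)-2-oxidopropan-2-yl]benzyl pentanoate (betaine) | CCCCC(=O)OCc1ccc([C@@]([O-])(CO[Si](C)(C)C(C)(C)C)C[S+](C)(C)=O)c(OCC=C)c1 | intermediate
16 | 3-(allyloxy)-4-[(2S)-2-{[(tert-butyldimethylsilyl)oxy]methyl}oxiran-2-yl]benzyl pentanoate | CCCCC(=O)OCc1ccc([C@@]2(CO[Si](C)(C)C(C)(C)C)CO2)c(OCC=C)c1 | intermediate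
17 | 3-(allyloxy)-4-[(2R)-2-(hydroxymethyl)oxiran-2-yl]benzyl pentanoate | CCCCC(=O)OCc1ccc([C@@]2(CO)CO2)c(OCC=C)c1 | intermediate
18 | acetic anhydride | CC(=O)OC(C)=O | starting material
19 | 4-[(2S)-2-(acetoxymethyl)oxiran-2-yl]-3-(allyloxy)benzyl pentanoate | CCCCC(=O)OCc1ccc([C@@]2(COC(C)=O)CO2)c(OCC=C)c1 | intermediate
20 | isobutyryl chloride (2-methylpropanoyl chloride) | CC(C)C(Cl)=O | starting material
21 | 4-[(2S)-2-(acetoxymethyl)oxiran-2-yl]-3-[(tributylstannyl)oxy]benzyl pentanoate | CCCCC(=O)OCc1ccc([C@@]2(COC(C)=O)CO2)c(O[Sn](CCCC)(CCCC)CCCC)c1 | intermediate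
22 | 4-[(2S)-2-(acetoxymethyl)oxiran-2-yl]-3-(isobutyryloxy)benzyl pentanoate (CNP0107520.1) | CCCCC(=O)OCc1ccc([C@@]2(COC(C)=O)CO2)c(OC(=O)C(C)C)c1 | target

Total step count: 10 (steps 3 and 6 are one-step side branches that supply the Weinreb amide and the ylide solution).
Longest linear sequence: 8 steps (1, 2, 4, 5, 7, 8, 9, 10) from methyl 4-bromo-3-hydroxybenzoate.

Steps most likely to fail

Step 7 (bears the label). What may go wrong: weak facial discrimination because the CH2OSi flank is larger than the methyl group of the proven substrates. Slow addition to the hindered, electron-rich ketone is the other danger, since enolisation with silyl migration or attack of the ylide on the pentanoate could then take over. The fallback uses known chemistry, sets out from ketone 12 and comes back at epoxy alcohol 17. Wittig methylenation (Ph3PCH3Br, KN(SiMe3)2, THF, 0 °C) should give the 1,1-disubstituted alkene 3-(allyloxy)-4-{3-[(tert-butyldimethylsilyl)oxy]prop-1-en-2-yl}benzyl pentanoate F1. Buffered Bu4NF/AcOH in THF should free the allylic alcohol 3-(allyloxy)-4-(3-hydroxyprop-1-en-2-yl)benzyl pentanoate F2. Sharpless asymmetric epoxidation (Ti(OiPr)4, D-(−)-diisopropyl tartrate, t-BuOOH, 4 Å molecular sieves, CH2Cl2, −20 °C) should then oxidise only the double bond of the allylic alcohol and give 17 with the (R) descriptor. The unnatural tartrate is chosen because the facial rule for 2-substituted allylic alcohols assigns it the (R)-2-substituted glycidol. Steps 9 and 10 follow unchanged, and material made this way would also serve to confirm the sense of induction of step 7.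

Step 10. What may go wrong: the oxygen unmasked ortho to the oxirane opens the ring or takes over the neighbouring acetyl group before it is acylated, or hydrostannolysis stalls while Bu3SnH is lost by palladium-catalysed dehydrocoupling. The fallback changes the order of events so that the oxirane is made after the phenol ester; it sets out from ketone 12 and comes back at target 22. Methylenation as above gives alkene F1. Deallylation with Pd(PPh3)4 and morpholine, harmless while no oxirane is present, should give the phenol 3-hydroxy-4-{3-[(tert-butyldimethylsilyl)oxy]prop-1-en-2-yl}benzyl pentanoate F3. Isobutyryl chloride and Et3N should give the aryl ester 2-{3-[(tert-butyldimethylsilyl)oxy]prop-1-en-2-yl}-5-[(pentanoyloxy)methyl]phenyl 2-methylpropanoate F4. HF·pyridine in THF/pyridine should remove the silyl group without touching the aryl ester and give the allylic alcohol 2-(3-hydroxyprop-1-en-2-yl)-5-[(pentanoyloxy)methyl]phenyl 2-methylpropanoate F5. Sharpless asymmetric epoxidation with D-(−)-diisopropyl tartrate should give the epoxy alcohol 2-[(2R)-2-(hydroxymethyl)oxiran-2-yl]-5-[(pentanoyloxy)methyl]phenyl 2-methylpropanoate F6, and acetylation (Ac2O, pyridine, 0 °C) should give 22.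

Step 4. What may go wrong: the aryllithium behaves as a base toward the amide (deprotonation next to the carbonyl or loss of the N-methoxy group) or adds to the allyl double bond on warming, so that acyl transfer stays incomplete. The fallback avoids a carbanion, sets out from alcohol 4 and comes back at ketone 12. Pentanoylation (pentanoyl chloride, pyridine, CH2Cl2) should give the bromo ester 3-(allyloxy)-4-bromobenzyl pentanoate F7. Stille coupling with tributyl(1-ethoxyvinyl)stannane (PdCl2(PPh3)2, toluene, 100 °C) should give the enol ether 3-(allyloxy)-4-(1-ethoxyvinyl)benzyl pentanoate F8, which dilute HCl hydrolyses to the methyl ketone 4-acetyl-3-(allyloxy)benzyl pentanoate F9. Soft enolisation (t-BuMe2SiOTf, Et3N, CH2Cl2, 0 °C) should give the silyl enol ether 3-(allyloxy)-4-{1-[(tert-butyldimethylsilyl)oxy]vinyl}benzyl pentanoate F10. Rubottom oxidation (mCPBA, NaHCO3, CH2Cl2, 0 °C) should pass through the silyloxy oxirane 3-(allyloxy)-4-{2-[(tert-butyldimethylsilyl)oxy]oxiran-2-yl}benzyl pentanoate F11 and deliver 12 by 1,4-silyl shift.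

Further compounds
F1 | step 7 | 3-(allyloxy)-4-{3-[(tert-butyldimethylsilyl)oxy]prop-1-en-2-yl}benzyl pentanoate | CCCCC(=O)OCc1ccc(C(=C)CO[Si](C)(C)C(C)(C)C)c(OCC=C)c1
F2 | step 7 | 3-(allyloxy)-4-(3-hydroxyprop-1-en-2-yl)benzyl pentanoate | CCCCC(=O)OCc1ccc(C(=C)CO)c(OCC=C)c1
F3 | step 10 | 3-hydroxy-4-{3-[(tert-butyldimethylsilyl)oxy]prop-1-en-2-yl}benzyl pentanoate | CCCCC(=O)OCc1ccc(C(=C)CO[Si](C)(C)C(C)(C)C)c(O)c1
F4 | step 10 | 2-{3-[(tert-butyldimethylsilyl)oxy]prop-1-en-2-yl}-5-[(pentanoyloxy)methyl]phenyl 2-methylpropanoate | CCCCC(=O)OCc1ccc(C(=C)CO[Si](C)(C)C(C)(C)C)c(OC(=O)C(C)C)c1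
F5 | step 10 | 2-(3-hydroxyprop-1-en-2-yl)-5-[(pentanoyloxy)methyl]phenyl 2-methylpropanoate | CCCCC(=O)OCc1ccc(C(=C)CO)c(OC(=O)C(C)C)c1
F6 | step 10 | 2-[(2R)-2-(hydroxymethyl)oxiran-2-yl]-5-[(pentanoyloxy)methyl]phenyl 2-methylpropanoate | CCCCC(=O)OCc1ccc([C@@]2(CO)CO2)c(OC(=O)C(C)C)c1
F7 | step 4 | 3-(allyloxy)-4-bromobenzyl pentanoate | CCCCC(=O)OCc1ccc(Br)c(OCC=C)c1
F8 | step 4 | 3-(allyloxy)-4-(1-ethoxyvinyl)benzyl pentanoate | CCCCC(=O)OCc1ccc(C(=C)OCC)c(OCC=C)c1
F9 | step 4 | 4-acetyl-3-(allyloxy)benzyl pentanoate | CCCCC(=O)OCc1ccc(C(C)=O)c(OCC=C)c1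
F10 | step 4 | 3-(allyloxy)-4-{1-[(tert-butyldimethylsilyl)oxy]vinyl}benzyl pentanoate | CCCCC(=O)OCc1ccc(C(=C)O[Si](C)(C)C(C)(C)C)c(OCC=C)c1
F11 | step 4 | 3-(allyloxy)-4-{2-[(tert-butyldimethylsilyl)oxy]oxiran-2-yl}benzyl pentanoate (racemic) | CCCCC(=O)OCc1ccc(C2(O[Si](C)(C)C(C)(C)C)CO2)c(OCC=C)c1
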